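## The problem

Pestaphilone D (30) is a 7,8-dihydro-6H-isochromen-6-one. A 4H-pyran (ring B: O2, C1, C8a, C4a, C4, C3) is fused through C4a–C8a to a carbocycle (ring A: C4a, C5, C6, C7, C8, C8a), and the C6 ketone is cross-conjugated with both enol-ether double bonds. Ring A carries a 7,8-trans diol: the tertiary carbinol C7 (7S, with a methyl group) next to the C6 ketone, and the secondary carbinol C8 (8R). C3 carries a trisubstituted (2R,3S)-epoxide whose second carbon bears an (E)-trisubstituted alkene followed by an anti 4R-methyl/5S-hydroxyl pair.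

The six stereocentres fall into three groups that are too far apart to control one another. The side-chain pair has to come from the chiral pool, the epoxide from a reagent-controlled epoxidation, and only C7 and C8 can influence each other.

Several groups will not survive rough treatment:
- the vinyl epoxide (protic and Lewis acids, low-valent metals, the free glycidic acid);
- the vinylogous-ester core (amines and strong nucleophiles at C1);
- the tertiary α-ketol and the C6/C8 β-hydroxy ketone relation (strong base);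
- any intermediate in which C8 is α to a ketone (epimerisation).

The feature that makes the key step possible is the acyloin C6(=O)–C7(OH)(CH3) with a fully substituted carbinol carbon. It is the retron of an acyl anion at C6 adding to a C7 methyl ketone held on C8. The six ring atoms C6, C5, C4a, C8a, C8, C7 are then already connected through a 4H-pyran-4-ylidene, whose fully substituted C4a blocks homoenolate chemistry.

## Retrosynthesis

**30 ⇒ 29.** The two secondary hydroxyls (C8 and side chain) are masked as tert-butyldimethylsilyl ethers. A single buffered fluoride treatment is the only operation after the ring closure, so the sensitive chromophore is exposed to one mild step.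

**29 ⇒ 28 (C6–C7, ring A).** The acyloin is cut between C6 and C7, giving the pyranylidene acetaldehyde 28 with a C8 silyloxy methyl ketone. Against the neighbouring cuts (C4a=C5 or C8–C8a), this one creates the quaternary C7 centre during ring closure under a chiral carbene, rather than requiring it to be made beforehand. The forward step must engage a donor-substituted aldehyde, pick one face of the ketone, and leave the α-silyloxy ketone centre C8 untouched.

**28 ⇒ 27 ⇒ 26 (C7 oxidation level).** The ketone cannot be present while carbon nucleophiles are used on the pyranone, so C7 is carried as a lactate-derived carbinol. It is protected as a triethylsilyl ether in 26, which can be cleaved (to 27) beside two tert-butyldimethylsilyl ethers, and is oxidised last under non-basic conditions.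

**26 ⇒ 24 (C4a=C5 and C5–C6).** The two-carbon aldehyde arm is cut from the carbonyl carbon of pyranone 24. One addition of (Z)-2-ethoxyvinyllithium and mild acidification of carbinol 25 replace a methyl addition, dehydration and formylation sequence, and avoid chloroiminium reagents in the presence of the epoxide.

**24 ⇒ 23 ⇒ 18 + 21 (C8–C8a).** The side arm is cut at the ring, giving magnesiated pyranone 22 (from iodide 18) and (S)-2-(triethylsilyloxy)propanal 21. The lactate centre controls C8 by Felkin–Anh addition and is later erased by the oxidation to 28. It therefore delivers both the C7 oxygen and the C8 configuration.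

**18 ⇒ 17 ⇒ 16 ⇒ 12 + 14 (ring B).** The pyranone is cut to the 1,3-diketone 17, which comes from aldol 16 of epoxy aldehyde 12 with the enolate 15 of iodo enone 14 (from 13). Carrying the iodine in with 14 fixes the C8a position and avoids electrophilic iodination in the presence of the side-chain alkene. The aldol/oxidation pair is preferred to acylation with an activated epoxy acid because 2-methyl-3-alkenyl glycidic acids decarboxylate readily.

**12 ⇒ 11 ⇒ 10 (epoxide).** The epoxide is cut back to dienol 10. Only the allylic double bond responds to titanium/tartrate epoxidation, so both regio- and face selectivity are reagent-controlled.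

**10 ⇒ 9 ⇒ 7 ⇒ 5 (diene).** The two (E)-trisubstituted double bonds are cut by successive Wittig reactions with the stabilised ylides 6 and 8. The formyl ylide 6 saves a reduction/oxidation pair.

**5 ⇒ 4 ⇒ 3 ⇒ 1 (anti methyl/hydroxyl pair).** The anti relation is the retron of the Fráter–Seebach methylation of ethyl (S)-3-hydroxybutanoate 1 through dianion 2. Aldehyde 21 comes from ethyl (S)-lactate 19 through 20.

## Roads not taken

**Alternative 1:** The cut is at C7–O and O2–C1, back to the aromatic keto-aldehyde A1. In the forward step a flavin-dependent monooxygenase of the AzaH family (O2, NADPH recycling) hydroxylates C7 and dearomatises ring A. The C3 ketone oxygen then condenses on the C1 aldehyde and gives the 8-oxo congener A2.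
- Merits: it is by far the shortest route. A1 is assembled by robust aromatic chemistry, C7 is set by the enzyme, and no protecting groups are needed on the core.
- Weak points: A2 is not the target. The C8 carbonyl must still be reduced regio- and diastereoselectively beside the C6 carbonyl and the electrophilic C1. Acceptance of A1 by the enzyme is open, since its side chain is an α,β-epoxy ketone with a branched alkenyl group rather than a simple acyl chain. Protein supply and cofactor recycling add a dependence that the flask route does not have.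
- Comparison: on step count and protecting-group economy this road is better. The chosen plan sets against it reliance on ordinary reagents only, and a C8 configuration fixed from lactate before ring closure, so that no late carbonyl differentiation is needed.

**Alternative 2:** The cut is at C4a=C5, back to pyranone A3, which carries the complete C8–C7–C6–C5 chain. In the forward step Me3SiOSO2CF3/2,6-lutidine makes the silyl enol ether of the C6 methyl ketone and the 4-siloxypyrylium ion. C5 adds to C4a, silanol is lost, and the tris-silyl ether A4 results.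
- Merits: no umpolung catalyst is needed. The pyranone carbonyl is used directly, which saves the two-carbon homologation and the late unveiling of a ketone. Both ring-A stereocentres are in place, so the closure creates none, and A4 is one deprotection from the target.
- Weak points: the quaternary C7 carbinol must be built before ring closure. An acetyl anion equivalent adding to a C7 methyl ketone next to the C8 silyl ether is expected, by the Felkin–Anh model, to give the 7,8-cis relation, so a less direct order of events or a separate asymmetric step is needed. The siloxypyrylium ion has a free C1, and attack of C5 there would also close a six-membered ring (C5, C6, C7, C8, C8a, C1). A silyl triflate is a strong Lewis acid for the vinyl epoxide.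
- Comparison: from the pyranone onward this road is as short or shorter. The chosen plan sets against it a C7 centre made in the ring-forming step under catalyst control, and conditions (weak amine base) that the epoxide tolerates.

**Alternative 3:** The cut is at C8–C8a, back to the pyranylidene ketone A5 with a tethered C8 aldehyde. In the forward step 1,4-diazabicyclo[2.2.2]octane (or PMe3) adds to C1, the dienolate attacks the aldehyde through C8a, and the catalyst is expelled to give A6.
- Merits: the C8 hydroxyl is formed free, which saves one protecting group. The conditions are neutral, and no intermediate has an epimerisable centre like that of 28.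
- Weak points: C8 is created in the step under 1,2-induction from a quaternary C7 whose three substituents differ little in size, and such adducts can equilibrate. C1 of a donor-substituted 4-ylidene-4H-pyran is a poor acceptor for the nucleophilic catalyst in a reaction that is slow even with good acceptors. A5 again needs the C7 quaternary centre made beforehand, on a hindered α-silyloxy aldehyde.
- Comparison: this road is better on protecting-group count. The chosen plan sets against it a C8 centre fixed by a well-understood aldehyde addition, and a ring closure with closer precedent.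

Key step: step 20

Assumption: the (5aS,10bR) enantiomer of the triazolium salt is taken to be the one that delivers C6 to the Re face of the C7 ketone; the enantiomeric salt is equally available and would be used if the sense proves opposite.

Naming note: "epoxyalkenyl" stands for the 3-[(2E,4R,5S)-5-[(tert-butyldimethylsilyl)oxy]-4-methylhex-2-en-2-yl]-2-methyloxiran-2-yl group. Its oxirane descriptors are given each time; the spatial arrangement is always that of 11.

## Route

Step 1
Reactants: 1 ethyl (S)-3-hydroxybutanoate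
Product: 3 ethyl (2S,3S)-3-hydroxy-2-methylbutanoate, via dilithium alkoxide enolate 2 (not isolated)
Conditions: LiN(iPr)2 (2.2 equiv), THF, −50 to −20 °C; MeI, DMPU, −78 to 0 °C
Reagents that add atoms: iodomethane, CI; lithium diisopropylamide, CC(C)N([Li])C(C)C (lithium of intermediate 2 only)
Why: Fráter–Seebach alkylation: the lithium-chelated alkoxide enolate is methylated on the face away from the C3 methyl group, giving the 2,3-anti (2S,3S) ester; C3 comes unchanged from 1.

Step 2
Reactants: 3 ethyl (2S,3S)-3-hydroxy-2-methylbutanoate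
Product: 4 ethyl (2S,3S)-3-[(tert-butyldimethylsilyl)oxy]-2-methylbutanoate
Conditions: t-BuMe2SiCl, imidazole, DMF, 23 °C
Reagents that add atoms: tert-butyldimethylsilyl chloride, CC(C)(C)[Si](C)(C)Cl
Why: Standard silylation of a secondary alcohol; this ether is meant to last until the final step.

Step 3
Reactants: 4 ethyl (2S,3S)-3-[(tert-butyldimethylsilyl)oxy]-2-methylbutanoate
Product: 5 (2S,3S)-3-[(tert-butyldimethylsilyl)oxy]-2-methylbutanal
Conditions: iBu2AlH (1.1 equiv), CH2Cl2, −78 °C; aq. KNaC4H4O6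
Reagents that add atoms: none
Why: Partial reduction of an ester: the aluminium hemiacetal is stable at −78 °C and releases the aldehyde only on work-up; 5 is used at once to avoid epimerisation at C2.

Step 4
Reactants: 5 (2S,3S)-3-[(tert-butyldimethylsilyl)oxy]-2-methylbutanal; 6 2-(triphenylphosphoranylidene)propanal
Product: 7 (2E,4R,5S)-5-[(tert-butyldimethylsilyl)oxy]-2,4-dimethylhex-2-enal
Conditions: toluene, 90 °C
Reagents that add atoms: none
Why: Wittig olefination with a formyl-stabilised ylide gives the (E)-2-methyl enal (formyl trans to the chain); the product enal is much less electrophilic than 5, so a second homologation is slow.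

Step 5
Reactants: 7 (2E,4R,5S)-5-[(tert-butyldimethylsilyl)oxy]-2,4-dimethylhex-2-enal; 8 ethyl 2-(triphenylphosphoranylidene)propanoate
Product: 9 ethyl (2E,4E,6R,7S)-7-[(tert-butyldimethylsilyl)oxy]-2,4,6-trimethylocta-2,4-dienoate
Conditions: toluene, 80 °C
Reagents that add atoms: none
Why: Wittig olefination with the ester-stabilised ylide sets the second (E)-trisubstituted double bond.

Step 6
Reactants: 9 ethyl (2E,4E,6R,7S)-7-[(tert-butyldimethylsilyl)oxy]-2,4,6-trimethylocta-2,4-dienoate
Product: 10 (2E,4E,6R,7S)-7-[(tert-butyldimethylsilyl)oxy]-2,4,6-trimethylocta-2,4-dien-1-ol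
Conditions: iBu2AlH (2.3 equiv), CH2Cl2, −78 °C
Reagents that add atoms: none
Why: 1,2-Reduction of the dienoate gives the allylic alcohol needed for directed epoxidation.

Step 7
Reactants: 10 (2E,4E,6R,7S)-7-[(tert-butyldimethylsilyl)oxy]-2,4,6-trimethylocta-2,4-dien-1-ol
Product: 11 [(2S,3S)-3-[(2E,4R,5S)-5-[(tert-butyldimethylsilyl)oxy]-4-methylhex-2-en-2-yl]-2-methyloxiran-2-yl]methanol
Conditions: Ti(OiPr)4 (10 mol %), L-(+)-diethyl tartrate (12 mol %), t-BuOOH, 4 Å MS, CH2Cl2, −20 °C
Reagents that add atoms: tert-butyl hydroperoxide, CC(C)(C)OO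
Why: Sharpless asymmetric epoxidation: only the allylic C2=C3 bond reacts, and L-(+)-tartrate delivers oxygen to the face that gives the (2S,3S)-epoxy alcohol of an (E)-2-methyl allylic alcohol; the remote C6/C7 centres do not interfere.

Step 8
Reactants: 11 [(2S,3S)-3-[(2E,4R,5S)-5-[(tert-butyldimethylsilyl)oxy]-4-methylhex-2-en-2-yl]-2-methyloxiran-2-yl]methanol
Product: 12 (2R,3S)-3-[(2E,4R,5S)-5-[(tert-butyldimethylsilyl)oxy]-4-methylhex-2-en-2-yl]-2-methyloxirane-2-carbaldehyde
Conditions: SO3·pyridine, DMSO, iPr2NEt, CH2Cl2, 0 °C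
Reagents that add atoms: none
Why: Parikh–Doering oxidation is non-acidic and routine for 2,3-epoxy alcohols; the aldehyde has no α-hydrogen and cannot epimerise.

Step 9
Reactants: 13 (E)-4-methoxybut-3-en-2-one
Product: 14 (Z)-3-iodo-4-methoxybut-3-en-2-one
Conditions: N-iodosuccinimide, AcOH, CH2Cl2, 23 °C; then Et3N, 0 °C
Reagents that add atoms: N-iodosuccinimide, O=C1CCC(=O)N1I
Why: Iodo-acetoxylation of the enol ether followed by amine-induced loss of acetic acid, the method used for α-iodination of β-methoxy acrylates; iodine enters at C3 only, which fixes the later pyranone regiochemistry.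

Step 10
Reactants: 12 (2R,3S)-3-[(2E,4R,5S)-5-[(tert-butyldimethylsilyl)oxy]-4-methylhex-2-en-2-yl]-2-methyloxirane-2-carbaldehyde; 14 (Z)-3-iodo-4-methoxybut-3-en-2-one
Product: 16 (4Z)-1-hydroxy-4-iodo-5-methoxy-1-[(2S,3S)-epoxyalkenyl]pent-4-en-3-one (both C1 epimers), via lithium enolate 15 (not isolated)
Conditions: 14, LiN(SiMe3)2, THF, −78 °C; then 12, −78 °C; aq. NH4Cl
Reagents that add atoms: lithium bis(trimethylsilyl)amide, C[Si](C)(C)N([Li])[Si](C)(C)C (lithium of intermediate 15 only)
Why: Kinetic deprotonation of the methyl ketone and aldol addition to the non-enolisable aldehyde 12; the new carbinol centre is removed in step 11, so its configuration does not matter.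

Step 11
Reactants: 16 (4Z)-1-hydroxy-4-iodo-5-methoxy-1-[(2S,3S)-epoxyalkenyl]pent-4-en-3-one
Product: 17 (4Z)-4-iodo-5-methoxy-1-[(2R,3S)-epoxyalkenyl]pent-4-ene-1,3-dione (enolised)
Conditions: Dess–Martin periodinane, NaHCO3, CH2Cl2, 0 to 23 °C
Reagents that add atoms: none
Why: Buffered Dess–Martin oxidation of a β-hydroxy ketone to the 1,3-diketone; 17 is taken on without chromatography.

Step 12
Reactants: 17 (4Z)-4-iodo-5-methoxy-1-[(2R,3S)-epoxyalkenyl]pent-4-ene-1,3-dione
Product: 18 5-iodo-2-[(2R,3S)-epoxyalkenyl]-4H-pyran-4-one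
Conditions: pyridinium p-toluenesulfonate (0.2 equiv), toluene, 45 °C
Reagents that add atoms: none
Why: Acid-catalysed 6-endo addition of the diketone enol oxygen to the β-methoxy enone with loss of methanol (γ-pyranone synthesis from β-methoxyvinyl 1,3-diketones); a pyridinium salt is the weakest useful acid, chosen for the sake of the vinyl epoxide.

Step 13
Reactants: 19 ethyl (S)-lactate
Product: 20 ethyl (S)-2-[(triethylsilyl)oxy]propanoate
Conditions: Et3SiCl, imidazole, CH2Cl2, 0 °C
Reagents that add atoms: chlorotriethylsilane, CC[Si](Cl)(CC)CC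
Why: Silylation; triethylsilyl is chosen because it can later be removed beside two tert-butyldimethylsilyl ethers.

Step 14
Reactants: 20 ethyl (S)-2-[(triethylsilyl)oxy]propanoate
Product: 21 (S)-2-[(triethylsilyl)oxy]propanal
Conditions: iBu2AlH (1.05 equiv), CH2Cl2, −78 °C; aq. KNaC4H4O6
Reagents that add atoms: none
Why: Partial reduction of an α-silyloxy ester at −78 °C, the usual route to O-silyl lactaldehydes; used without storage.

Step 15
Reactants: 18 5-iodo-2-[(2R,3S)-epoxyalkenyl]-4H-pyran-4-one; 21 (S)-2-[(triethylsilyl)oxy]propanal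
Product: 23 5-[(1R,2S)-1-hydroxy-2-[(triethylsilyl)oxy]propyl]-2-[(2R,3S)-epoxyalkenyl]-4H-pyran-4-one, via pyranonylmagnesium chloride 22 (not isolated)
Conditions: iPrMgCl·LiCl (1.1 equiv), THF, −40 °C; then 21, −78 to −40 °C; aq. NH4Cl at −40 °C
Reagents that add atoms: isopropylmagnesium chloride–lithium chloride, CC(C)[Mg]Cl.[Li]Cl (MgCl of intermediate 22 only)
Why: Iodine–magnesium exchange of an α-iodo-β-alkoxy enone is faster at −40 °C than attack on the vinylogous-ester carbonyl or the epoxide. Addition to the α-silyloxy aldehyde follows the polar Felkin–Anh model (attack anti to the C–OSiEt3 bond) and should favour the 1,2-anti carbinol (C8 R); the minor syn epimer is removed by chromatography.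

Step 16
Reactants: 23 5-[(1R,2S)-1-hydroxy-2-[(triethylsilyl)oxy]propyl]-2-[(2R,3S)-epoxyalkenyl]-4H-pyran-4-one
Product: 24 5-[(1R,2S)-1-[(tert-butyldimethylsilyl)oxy]-2-[(triethylsilyl)oxy]propyl]-2-[(2R,3S)-epoxyalkenyl]-4H-pyran-4-one
Conditions: t-BuMe2SiOSO2CF3, 2,6-lutidine, CH2Cl2, −78 °C
Reagents that add atoms: tert-butyldimethylsilyl trifluoromethanesulfonate, CC(C)(C)[Si](C)(C)OS(=O)(=O)C(F)(F)F
Why: Silyl triflate/2,6-lutidine protection of a hindered secondary alcohol; at −78 °C with excess base the epoxide is not opened.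

Step 17
Reactants: 24 5-[(1R,2S)-1-[(tert-butyldimethylsilyl)oxy]-2-[(triethylsilyl)oxy]propyl]-2-[(2R,3S)-epoxyalkenyl]-4H-pyran-4-one
Product: 26 (2Z)-2-[5-[(1R,2S)-1-[(tert-butyldimethylsilyl)oxy]-2-[(triethylsilyl)oxy]propyl]-2-[(2R,3S)-epoxyalkenyl]-4H-pyran-4-ylidene]acetaldehyde, via ethoxyvinyl carbinol 25 (not isolated)
Conditions: (Z)-BrCH=CHOEt, n-BuLi, THF, −78 °C; add 24, −78 to −40 °C; then aq. NaH2PO4 (pH 4–5), THF, 0 °C
Reagents that add atoms: (Z)-1-bromo-2-ethoxyethene, CCO/C=C\Br; water, O
Why: 1,2-Addition of an alkenyllithium to the pyranone carbonyl, then ionisation of the doubly allylic tertiary carbinol on mild acidification (the way 4-substituted pyrylium ions and 4-ylidene-4H-pyrans are made). Water adds at the ethoxy-bearing carbon and ethanol is lost, as in the 2-ethoxyvinyllithium enal homologation of ketones. The exocyclic double bond of the push–pull aldehyde forms as an interconverting Z/E mixture; the Z isomer is drawn.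

Step 18
Reactants: 26 (2Z)-2-[5-[(1R,2S)-1-[(tert-butyldimethylsilyl)oxy]-2-[(triethylsilyl)oxy]propyl]-2-[(2R,3S)-epoxyalkenyl]-4H-pyran-4-ylidene]acetaldehyde
Product: 27 (2Z)-2-[5-[(1R,2S)-1-[(tert-butyldimethylsilyl)oxy]-2-hydroxypropyl]-2-[(2R,3S)-epoxyalkenyl]-4H-pyran-4-ylidene]acetaldehyde
Conditions: HF·pyridine, pyridine, THF, 0 °C
Reagents that add atoms: none
Why: Buffered HF·pyridine cleaves a secondary triethylsilyl ether much faster than secondary tert-butyldimethylsilyl ethers and is tolerated by epoxides.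

Step 19
Reactants: 27 (2Z)-2-[5-[(1R,2S)-1-[(tert-butyldimethylsilyl)oxy]-2-hydroxypropyl]-2-[(2R,3S)-epoxyalkenyl]-4H-pyran-4-ylidene]acetaldehyde
Product: 28 (2Z)-2-[5-[(1R)-1-[(tert-butyldimethylsilyl)oxy]-2-oxopropyl]-2-[(2R,3S)-epoxyalkenyl]-4H-pyran-4-ylidene]acetaldehyde
Conditions: Dess–Martin periodinane, NaHCO3, CH2Cl2, 0 °C
Reagents that add atoms: none
Why: Buffered Dess–Martin oxidation gives the methyl ketone without base, so the now enolisable C8 centre is not exposed; 28 is used directly.

Step 20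
Reactants: 28 (2Z)-2-[5-[(1R)-1-[(tert-butyldimethylsilyl)oxy]-2-oxopropyl]-2-[(2R,3S)-epoxyalkenyl]-4H-pyran-4-ylidene]acetaldehyde
Product: 29 (7S,8R)-8-[(tert-butyldimethylsilyl)oxy]-7-hydroxy-7-methyl-3-[(2R,3S)-epoxyalkenyl]-7,8-dihydro-6H-isochromen-6-one
Conditions: (5aS,10bR)-2-(pentafluorophenyl)-5a,10b-dihydro-4H,6H-indeno[2,1-b][1,2,4]triazolo[4,3-d][1,4]oxazin-2-ium tetrafluoroborate (20 mol %), Et3N (20 mol %), degassed toluene, 23 to 40 °C
Reagents that add atoms: none
Why: The triazolylidene freed by Et3N adds to the C6 aldehyde of 28; proton transfer gives the hydroxy-enamine (acyl anion equivalent), whose C6 attacks the C7 ketone, and proton transfer with loss of the carbene gives the tertiary α-ketol 29. The closest known reaction type is the triazolium-catalysed intramolecular crossed aldehyde–ketone benzoin cyclisation to six-membered tertiary α-ketols; the aldehyde here is a vinylogous formate, a poorer acceptor for the carbene than the aryl and alkyl aldehydes used so far, but for the same reason it cannot serve as the electrophile of a homo-benzoin reaction. Ring A (C6, C5, C4a, C8a, C8, C7) closes in a 6-exo-trig mode. The new stereocentre C7 is set by the catalyst, which must deliver C6 to the Re face of the ketone; in the favoured half-chair the ketone oxygen is pseudo-equatorial and hydrogen-bonded to the enaminol OH, the methyl group is pseudo-axial and away from the triazolium, and the C8 silyloxy group is pseudo-equatorial and antiperiplanar to the forming bond, which gives the 7,8-trans arrangement (7S). Chemoselectivity comes from the substrate: the aldehyde has no α-hydrogen for an aldol pathway, homoenolate reaction at the fully substituted C4a would break the pyran conjugation and could only close a four-membered ring, and the Z/E isomers about C4a=C5 interconvert through the pyrylium enolate form, so the reactive Z isomer is replenished. Configurational integrity at C8 depends on a weak, substoichiometric base in a non-polar solvent.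

Step 21
Reactants: 29 (7S,8R)-8-[(tert-butyldimethylsilyl)oxy]-7-hydroxy-7-methyl-3-[(2R,3S)-epoxyalkenyl]-7,8-dihydro-6H-isochromen-6-one
Product: 30 pestaphilone D, (7S,8R)-7,8-dihydroxy-3-[(2R,3S)-3-[(2E,4R,5S)-5-hydroxy-4-methylhex-2-en-2-yl]-2-methyloxiran-2-yl]-7-methyl-7,8-dihydro-6H-isochromen-6-one
Conditions: Bu4NF, AcOH (1:1), THF, 0 to 23 °C
Reagents that add atoms: none
Why: Fluoride cleavage of both silyl ethers; acetic acid keeps the medium non-basic for the α-ketol, the β-hydroxy ketone relation and the vinylogous ester, and the epoxide is inert to buffered fluoride.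

## Compound list

1 | ethyl (S)-3-hydroxybutanoate | C[C@H](O)CC(=O)OCC | starting material
2 | dilithium alkoxide enolate of 1 (chelated dianion) | [Li]OC(OCC)=C[C@H](C)O[Li] | intermediate (not isolated)
3 | ethyl (2S,3S)-3-hydroxy-2-methylbutanoate | CCOC(=O)[C@@H](C)[C@H](C)O | intermediate
4 | ethyl (2S,3S)-3-[(tert-butyldimethylsilyl)oxy]-2-methylbutanoate | CCOC(=O)[C@@H](C)[C@H](C)O[Si](C)(C)C(C)(C)C | intermediate
5 | (2S,3S)-3-[(tert-butyldimethylsilyl)oxy]-2-methylbutanal | O=C[C@@H](C)[C@H](C)O[Si](C)(C)C(C)(C)C | intermediate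
6 | 2-(triphenylphosphoranylidene)propanal | CC(C=O)=P(c1ccccc1)(c1ccccc1)c1ccccc1 | starting material
7 | (2E,4R,5S)-5-[(tert-butyldimethylsilyl)oxy]-2,4-dimethylhex-2-enal | O=C/C(C)=C/[C@@H](C)[C@H](C)O[Si](C)(C)C(C)(C)C | intermediate
8 | ethyl 2-(triphenylphosphoranylidene)propanoate | CCOC(=O)C(C)=P(c1ccccc1)(c1ccccc1)c1ccccc1 | starting material
9 | ethyl (2E,4E,6R,7S)-7-[(tert-butyldimethylsilyl)oxy]-2,4,6-trimethylocta-2,4-dienoate | CCOC(=O)/C(C)=C/C(C)=C/[C@@H](C)[C@H](C)O[Si](C)(C)C(C)(C)C | intermediate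
10 | (2E,4E,6R,7S)-7-[(tert-butyldimethylsilyl)oxy]-2,4,6-trimethylocta-2,4-dien-1-ol | OC/C(C)=C/C(C)=C/[C@@H](C)[C@H](C)O[Si](C)(C)C(C)(C)C | intermediate
11 | [(2S,3S)-3-[(2E,4R,5S)-5-[(tert-butyldimethylsilyl)oxy]-4-methylhex-2-en-2-yl]-2-methyloxiran-2-yl]methanol | C/C(=C\[C@@H](C)[C@H](C)O[Si](C)(C)C(C)(C)C)[C@@H]1O[C@@]1(C)CO | intermediate
12 | (2R,3S)-3-[(2E,4R,5S)-5-[(tert-butyldimethylsilyl)oxy]-4-methylhex-2-en-2-yl]-2-methyloxirane-2-carbaldehyde | C/C(=C\[C@@H](C)[C@H](C)O[Si](C)(C)C(C)(C)C)[C@@H]1O[C@@]1(C)C=O | intermediate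
13 | (E)-4-methoxybut-3-en-2-one | CO/C=C/C(C)=O | starting material
14 | (Z)-3-iodo-4-methoxybut-3-en-2-one | CO/C=C(\I)C(C)=O | intermediate
15 | lithium enolate of 14 (lithium (Z)-3-iodo-4-methoxybuta-1,3-dien-2-olate) | C=C(O[Li])/C(I)=C/OC | intermediate (not isolated)
16 | (4Z)-1-hydroxy-4-iodo-5-methoxy-1-[(2S,3S)-epoxyalkenyl]pent-4-en-3-one, both C1 epimers | C/C(=C\[C@@H](C)[C@H](C)O[Si](C)(C)C(C)(C)C)[C@@H]1O[C@@]1(C)C(O)CC(=O)/C(I)=C/OC | intermediate
17 | (4Z)-4-iodo-5-methoxy-1-[(2R,3S)-epoxyalkenyl]pent-4-ene-1,3-dione | C/C(=C\[C@@H](C)[C@H](C)O[Si](C)(C)C(C)(C)C)[C@@H]1O[C@@]1(C)C(=O)CC(=O)/C(I)=C/OC | intermediate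
18 | 5-iodo-2-[(2R,3S)-epoxyalkenyl]-4H-pyran-4-one | C/C(=C\[C@@H](C)[C@H](C)O[Si](C)(C)C(C)(C)C)[C@@H]1O[C@@]1(C)C1=CC(=O)C(I)=CO1 | intermediate
19 | ethyl (S)-lactate | C[C@H](O)C(=O)OCC | starting material
20 | ethyl (S)-2-[(triethylsilyl)oxy]propanoate | C[C@H](O[Si](CC)(CC)CC)C(=O)OCC | intermediate
21 | (S)-2-[(triethylsilyl)oxy]propanal | C[C@H](O[Si](CC)(CC)CC)C=O | intermediate
22 | [4-oxo-6-[(2R,3S)-epoxyalkenyl]-4H-pyran-3-yl]magnesium chloride (LiCl complex) | C/C(=C\[C@@H](C)[C@H](C)O[Si](C)(C)C(C)(C)C)[C@@H]1O[C@@]1(C)C1=CC(=O)C([Mg]Cl)=CO1 | intermediate (not isolated)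
23 | 5-[(1R,2S)-1-hydroxy-2-[(triethylsilyl)oxy]propyl]-2-[(2R,3S)-epoxyalkenyl]-4H-pyran-4-one | C/C(=C\[C@@H](C)[C@H](C)O[Si](C)(C)C(C)(C)C)[C@@H]1O[C@@]1(C)C1=CC(=O)C(=CO1)[C@@H](O)[C@H](C)O[Si](CC)(CC)CC | intermediate
24 | 5-[(1R,2S)-1-[(tert-butyldimethylsilyl)oxy]-2-[(triethylsilyl)oxy]propyl]-2-[(2R,3S)-epoxyalkenyl]-4H-pyran-4-one | C/C(=C\[C@@H](C)[C@H](C)O[Si](C)(C)C(C)(C)C)[C@@H]1O[C@@]1(C)C1=CC(=O)C(=CO1)[C@@H](O[Si](C)(C)C(C)(C)C)[C@H](C)O[Si](CC)(CC)CC | intermediate
25 | 4-[(Z)-2-ethoxyethenyl]-4-hydroxy-4H-pyran adduct of 24, both C4 epimers | C/C(=C\[C@@H](C)[C@H](C)O[Si](C)(C)C(C)(C)C)[C@@H]1O[C@@]1(C)C1=CC(O)(/C=C\OCC)C(=CO1)[C@@H](O[Si](C)(C)C(C)(C)C)[C@H](C)O[Si](CC)(CC)CC | intermediate (not isolated)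
26 | (2Z)-2-[5-[(1R,2S)-1-[(tert-butyldimethylsilyl)oxy]-2-[(triethylsilyl)oxy]propyl]-2-[(2R,3S)-epoxyalkenyl]-4H-pyran-4-ylidene]acetaldehyde | C/C(=C\[C@@H](C)[C@H](C)O[Si](C)(C)C(C)(C)C)[C@@H]1O[C@@]1(C)C1=C/C(=C/C=O)C(=CO1)[C@@H](O[Si](C)(C)C(C)(C)C)[C@H](C)O[Si](CC)(CC)CC | intermediate
27 | (2Z)-2-[5-[(1R,2S)-1-[(tert-butyldimethylsilyl)oxy]-2-hydroxypropyl]-2-[(2R,3S)-epoxyalkenyl]-4H-pyran-4-ylidene]acetaldehyde | C/C(=C\[C@@H](C)[C@H](C)O[Si](C)(C)C(C)(C)C)[C@@H]1O[C@@]1(C)C1=C/C(=C/C=O)C(=CO1)[C@@H](O[Si](C)(C)C(C)(C)C)[C@H](C)O | intermediate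
28 | (2Z)-2-[5-[(1R)-1-[(tert-butyldimethylsilyl)oxy]-2-oxopropyl]-2-[(2R,3S)-epoxyalkenyl]-4H-pyran-4-ylidene]acetaldehyde | C/C(=C\[C@@H](C)[C@H](C)O[Si](C)(C)C(C)(C)C)[C@@H]1O[C@@]1(C)C1=C/C(=C/C=O)C(=CO1)[C@@H](O[Si](C)(C)C(C)(C)C)C(C)=O | intermediate
29 | (7S,8R)-8-[(tert-butyldimethylsilyl)oxy]-7-hydroxy-7-methyl-3-[(2R,3S)-epoxyalkenyl]-7,8-dihydro-6H-isochromen-6-one | C/C(=C\[C@@H](C)[C@H](C)O[Si](C)(C)C(C)(C)C)[C@@H]1O[C@@]1(C)C1=CC2=CC(=O)[C@@](C)(O)[C@H](O[Si](C)(C)C(C)(C)C)C2=CO1 | intermediate
30 | pestaphilone D, (7S,8R)-7,8-dihydroxy-3-[(2R,3S)-3-[(2E,4R,5S)-5-hydroxy-4-methylhex-2-en-2-yl]-2-methyloxiran-2-yl]-7-methyl-7,8-dihydro-6H-isochromen-6-one | C/C(=C\[C@@H](C)[C@H](C)O)[C@@H]1O[C@@]1(C)C1=CC2=CC(=O)[C@@](C)(O)[C@H](O)C2=CO1 | target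

## Step count and least certain steps

Total: 21 steps. Longest linear sequence: 18 steps (steps 1–8, 10–12 and 15–21). Steps 9, 13 and 14 are side branches.

**Step 20 (key step).**
- What may go wrong: slow carbene addition to the donor-stabilised aldehyde, which would prolong exposure of 28 to base and so favour epimerisation at C8; and attack on the wrong ketone face if the catalyst and the C8 substituent are mismatched. The simple Felkin–Anh arrangement with the ketone oxygen pseudo-axial would lead to the 7,8-cis isomer, so catalyst control is essential.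
- Fallback (sets out from 23, returns at 30): the C8 stereocentre is taken out of the carbene step. 23 is silylated with Et3SiOSO2CF3/2,6-lutidine to the bis(triethylsilyl) ether F1. The homologation of step 17 gives the pyranylidene acetaldehyde F2. HF·pyridine frees both carbinols to give the diol F3. Swern oxidation gives the 1,2-diketone F4, which has a strongly activated C7 acceptor and no epimerisable centre. The same triazolium salt with Et3N closes ring A to the 8-oxo α-ketol F5, with C7 set by the catalyst alone. NaBH4/CeCl3 in MeOH at −78 °C should reduce the more electrophilic C8 carbonyl from the face opposite the C7 methyl group and give the 7,8-trans diol F6; differentiation of C8 from C6 is the point to watch. Bu4NF/AcOH then gives 30.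

**Step 15.**
- What may go wrong: modest Felkin–Anh facial selectivity in the addition to 21; ring opening of the magnesiated pyranone 22 by β-elimination if the exchange is run too warm; and triethylsilyl migration from the C7 oxygen to the new magnesium alkoxide.
- Fallback (sets out from 23 as a mixture of C8 epimers, returns at 23): the mixture is oxidised with Dess–Martin periodinane to the 5-acylpyranone F7. Corey–Bakshi–Shibata reduction (B-methyl oxazaborolidine, catecholborane, −78 °C; the catalyst enantiomer that gives the 1R carbinol) then sets C8 under reagent control rather than by addition to the aldehyde.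

**Step 17.**
- What may go wrong: competing conjugate addition of the alkenyllithium at the unsubstituted C1–H position of the pyranone, or loss of the triethylsilyl ether and opening of the vinyl epoxide during the acidic unveiling of the aldehyde.
- Fallback (sets out from 24, returns at 26): MeMgBr is added to the pyranone carbonyl at −78 °C to give the tertiary carbinol F8, which loses water on work-up to the 4-methylidene-4H-pyran F9. Vilsmeier formylation of the exocyclic methylene carbon with preformed Me2N=CHCl chloride in CH2Cl2/2,6-lutidine at −20 °C gives the vinylogous iminium salt F10, and aq. NaHCO3 hydrolyses it to 26.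

**Step 10.**
- What may go wrong: decomposition of the α-iodo enolate 15 (halogen transfer or self-condensation) before it meets the hindered aldehyde 12.
- Fallback (sets out from 12 and 13, returns at 18): the aldol is run with the parent enone 13 under the conditions of step 10 to give the aldol F11. Dess–Martin oxidation gives the diketone F12, and pyridinium p-toluenesulfonate closes it to the 5-unsubstituted pyranone F13. Iodination with N-iodosuccinimide in MeCN then places iodine at C5, the less hindered α-carbon next to the unsubstituted C6. Chemoselectivity against the side-chain alkene is the reason this order is not the first choice.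

## Further compounds

F1 | step 20 | 5-[(1R,2S)-1,2-bis[(triethylsilyl)oxy]propyl]-2-[(2R,3S)-epoxyalkenyl]-4H-pyran-4-one | C/C(=C\[C@@H](C)[C@H](C)O[Si](C)(C)C(C)(C)C)[C@@H]1O[C@@]1(C)C1=CC(=O)C(=CO1)[C@@H](O[Si](CC)(CC)CC)[C@H](C)O[Si](CC)(CC)CC
F2 | step 20 | (2Z)-2-[5-[(1R,2S)-1,2-bis[(triethylsilyl)oxy]propyl]-2-[(2R,3S)-epoxyalkenyl]-4H-pyran-4-ylidene]acetaldehyde | C/C(=C\[C@@H](C)[C@H](C)O[Si](C)(C)C(C)(C)C)[C@@H]1O[C@@]1(C)C1=C/C(=C/C=O)C(=CO1)[C@@H](O[Si](CC)(CC)CC)[C@H](C)O[Si](CC)(CC)CC
F3 | step 20 | (2Z)-2-[5-[(1R,2S)-1,2-dihydroxypropyl]-2-[(2R,3S)-epoxyalkenyl]-4H-pyran-4-ylidene]acetaldehyde | C/C(=C\[C@@H](C)[C@H](C)O[Si](C)(C)C(C)(C)C)[C@@H]1O[C@@]1(C)C1=C/C(=C/C=O)C(=CO1)[C@@H](O)[C@H](C)O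
F4 | step 20 | (2Z)-2-[5-(2-oxopropanoyl)-2-[(2R,3S)-epoxyalkenyl]-4H-pyran-4-ylidene]acetaldehyde | C/C(=C\[C@@H](C)[C@H](C)O[Si](C)(C)C(C)(C)C)[C@@H]1O[C@@]1(C)C1=C/C(=C/C=O)C(=CO1)C(=O)C(C)=O
F5 | step 20 | (7R)-7-hydroxy-7-methyl-3-[(2R,3S)-epoxyalkenyl]-6H-isochromene-6,8(7H)-dione (spatial arrangement at C7 as in 29) | C/C(=C\[C@@H](C)[C@H](C)O[Si](C)(C)C(C)(C)C)[C@@H]1O[C@@]1(C)C1=CC2=CC(=O)[C@@](C)(O)C(=O)C2=CO1
F6 | step 20 | (7S,8R)-7,8-dihydroxy-7-methyl-3-[(2R,3S)-epoxyalkenyl]-7,8-dihydro-6H-isochromen-6-one | C/C(=C\[C@@H](C)[C@H](C)O[Si](C)(C)C(C)(C)C)[C@@H]1O[C@@]1(C)C1=CC2=CC(=O)[C@@](C)(O)[C@H](O)C2=CO1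
F7 | step 15 | 2-[(2R,3S)-epoxyalkenyl]-5-[(2S)-2-[(triethylsilyl)oxy]propanoyl]-4H-pyran-4-one | C/C(=C\[C@@H](C)[C@H](C)O[Si](C)(C)C(C)(C)C)[C@@H]1O[C@@]1(C)C1=CC(=O)C(=CO1)C(=O)[C@H](C)O[Si](CC)(CC)CC
F8 | step 17 | 3-[(1R,2S)-1-[(tert-butyldimethylsilyl)oxy]-2-[(triethylsilyl)oxy]propyl]-4-methyl-6-[(2R,3S)-epoxyalkenyl]-4H-pyran-4-ol, both C4 epimers | C/C(=C\[C@@H](C)[C@H](C)O[Si](C)(C)C(C)(C)C)[C@@H]1O[C@@]1(C)C1=CC(C)(O)C(=CO1)[C@@H](O[Si](C)(C)C(C)(C)C)[C@H](C)O[Si](CC)(CC)CC
F9 | step 17 | 5-[(1R,2S)-1-[(tert-butyldimethylsilyl)oxy]-2-[(triethylsilyl)oxy]propyl]-4-methylidene-2-[(2R,3S)-epoxyalkenyl]-4H-pyran | C/C(=C\[C@@H](C)[C@H](C)O[Si](C)(C)C(C)(C)C)[C@@H]1O[C@@]1(C)C1=CC(=C)C(=CO1)[C@@H](O[Si](C)(C)C(C)(C)C)[C@H](C)O[Si](CC)(CC)CC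
F10 | step 17 | 3-[(1R,2S)-1-[(tert-butyldimethylsilyl)oxy]-2-[(triethylsilyl)oxy]propyl]-4-[(E)-2-(dimethylamino)ethenyl]-6-[(2R,3S)-epoxyalkenyl]pyrylium chloride | C/C(=C\[C@@H](C)[C@H](C)O[Si](C)(C)C(C)(C)C)[C@@H]1O[C@@]1(C)c1cc(/C=C/N(C)C)c(c[o+]1)[C@@H](O[Si](C)(C)C(C)(C)C)[C@H](C)O[Si](CC)(CC)CC.[Cl-]
F11 | step 10 | (4E)-1-hydroxy-5-methoxy-1-[(2S,3S)-epoxyalkenyl]pent-4-en-3-one, both C1 epimers | C/C(=C\[C@@H](C)[C@H](C)O[Si](C)(C)C(C)(C)C)[C@@H]1O[C@@]1(C)C(O)CC(=O)/C=C/OC
F12 | step 10 | (4E)-5-methoxy-1-[(2R,3S)-epoxyalkenyl]pent-4-ene-1,3-dione | C/C(=C\[C@@H](C)[C@H](C)O[Si](C)(C)C(C)(C)C)[C@@H]1O[C@@]1(C)C(=O)CC(=O)/C=C/OC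
F13 | step 10 | 2-[(2R,3S)-epoxyalkenyl]-4H-pyran-4-one | C/C(=C\[C@@H](C)[C@H](C)O[Si](C)(C)C(C)(C)C)[C@@H]1O[C@@]1(C)C1=CC(=O)C=CO1
A1 | alternative 1 | 2,4-dihydroxy-6-[2-[(2R,3S)-3-[(2E,4R,5S)-5-hydroxy-4-methylhex-2-en-2-yl]-2-methyloxiran-2-yl]-2-oxoethyl]-3-methylbenzaldehyde | C/C(=C\[C@@H](C)[C@H](C)O)[C@@H]1O[C@@]1(C)C(=O)Cc1cc(O)c(C)c(O)c1C=O
A2 | alternative 1 | (7R)-7-hydroxy-3-[(2R,3S)-3-[(2E,4R,5S)-5-hydroxy-4-methylhex-2-en-2-yl]-2-methyloxiran-2-yl]-7-methyl-6H-isochromene-6,8(7H)-dione (8-oxo congener of 30) | C/C(=C\[C@@H](C)[C@H](C)O)[C@@H]1O[C@@]1(C)C1=CC2=CC(=O)[C@@](C)(O)C(=O)C2=CO1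
A3 | alternative 2 | 5-[(1R,2S)-2-methyl-3-oxo-1,2-bis[(triethylsilyl)oxy]butyl]-2-[(2R,3S)-epoxyalkenyl]-4H-pyran-4-one | C/C(=C\[C@@H](C)[C@H](C)O[Si](C)(C)C(C)(C)C)[C@@H]1O[C@@]1(C)C1=CC(=O)C(=CO1)[C@@H](O[Si](CC)(CC)CC)[C@](C)(O[Si](CC)(CC)CC)C(C)=O
A4 | alternative 2 | (7S,8R)-7-methyl-7,8-bis[(triethylsilyl)oxy]-3-[(2R,3S)-epoxyalkenyl]-7,8-dihydro-6H-isochromen-6-one | C/C(=C\[C@@H](C)[C@H](C)O[Si](C)(C)C(C)(C)C)[C@@H]1O[C@@]1(C)C1=CC2=CC(=O)[C@@](C)(O[Si](CC)(CC)CC)[C@H](O[Si](CC)(CC)CC)C2=CO1
A5 | alternative 3 | (2S)-2-methyl-3-oxo-4-[2-[(2R,3S)-epoxyalkenyl]-4H-pyran-4-ylidene]-2-[(triethylsilyl)oxy]butanal (acyl group syn to C8a) | C/C(=C\[C@@H](C)[C@H](C)O[Si](C)(C)C(C)(C)C)[C@@H]1O[C@@]1(C)C1=C/C(=C/C(=O)[C@@](C)(O[Si](CC)(CC)CC)C=O)C=CO1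
A6 | alternative 3 | (7S,8R)-8-hydroxy-7-methyl-7-[(triethylsilyl)oxy]-3-[(2R,3S)-epoxyalkenyl]-7,8-dihydro-6H-isochromen-6-one | C/C(=C\[C@@H](C)[C@H](C)O[Si](C)(C)C(C)(C)C)[C@@H]1O[C@@]1(C)C1=CC2=CC(=O)[C@@](C)(O[Si](CC)(CC)CC)[C@H](O)C2=CO1
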